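**Strategy.** The ten-membered ring is closed last across C3–C4 by an intramolecular Negishi coupling between a C3 alkylzinc and a C4 1,1-dibromoalkene. The step exploits the trisubstituted 4E olefin (C4=C5) of the carbocycle: palladium inserts into the bromide trans to C6, so ring closure alone fixes the E geometry and leaves the cis bromide as the socket for the C15 methyl. The precursor is an unzipped (S)-carvone: its cyclohexene (C5–C10) sets C6–C9 under cyclic control and carries the cis-fused methylene lactone; ozonolysis of C5=C10 then gives a C10 ketone (Z-selective Wittig, C1–C3) and a C5 aldehyde (dibromo-olefination).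

Key step: step 16

Remark: atom labels C1–C15 follow germacrane numbering of the target (lactone O on C6, ring fusion C7, ester on C8, OH on C9, C14 on C10, C15 on C4, C11–C13 the methylene lactone). The SMILES is read as the 6,7-cis-fused lactone, 1(10)Z,4E isomer carrying a (2S,3S)-2,3-epoxy-2-methylbutanoate. On the carvone-derived ring, O6, C11 and O9 lie on one face and O8 on the other.

Step 1
Reactants: 1 (S)-(+)-carvone
Product: 3 (5R,6R)-2-methyl-5-(prop-1-en-2-yl)-6-[(triethylsilyl)oxy]cyclohex-2-en-1-one, via triethylsilyl dienol ether 2 (not isolated)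
Conditions: LiN(i-Pr)2, THF, −78 °C; Et3SiCl; then dimethyldioxirane, acetone/CH2Cl2, −40 to 0 °C
Reagents that add atoms: chlorotriethylsilane CC[Si](Cl)(CC)CC; dimethyldioxirane CC1(C)OO1
Why: Kinetic α′-deprotonation and O-silylation give the cross-conjugated dienol ether, whose electron-rich C8=C9 bond is epoxidised anti to the C7 isopropenyl group and rearranges by silyl shift to the trans α′-silyloxy enone (Rubottom oxidation), which sets C8.

Step 2
Reactants: 3 α′-silyloxy enone
Product: 4 (1R,5R,6R)-2-methyl-5-(prop-1-en-2-yl)-6-[(triethylsilyl)oxy]cyclohex-2-en-1-ol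
Conditions: NaBH4, CeCl3·7H2O, MeOH, −78 °C
Reagents that add atoms: none
Why: Luche 1,2-reduction by axial hydride delivery gives the equatorial C9 alcohol, trans to the C8 silyloxy group and cis to the isopropenyl group, as in the reduction of carvone to cis-carveol.

Step 3
Reactants: 4 allylic alcohol
Product: 5 tert-butyl(dimethyl)silyl ether of 4
Conditions: t-BuMe2SiOTf, 2,6-lutidine, CH2Cl2, −78 to 0 °C
Reagents that add atoms: tert-butyldimethylsilyl trifluoromethanesulfonate CC(C)(C)[Si](C)(C)OS(=O)(=O)C(F)(F)F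
Why: Silyl triflate silylation of the hindered secondary allylic alcohol installs the robust O9 group that outlasts the more labile O8 triethylsilyl ether.

Step 4
Reactants: 5 bis-silyl ether
Product: 6 (4R,5R,6R)-4-[(tert-butyldimethylsilyl)oxy]-3-methyl-6-(prop-1-en-2-yl)-5-[(triethylsilyl)oxy]cyclohex-2-en-1-one
Conditions: CrO3, 3,5-dimethylpyrazole, CH2Cl2, −20 °C
Reagents that add atoms: chromium trioxide O=[Cr](=O)=O
Why: CrO3–3,5-dimethylpyrazole allylic oxidation converts the only ring allylic methylene (C6) into the enone carbonyl, the C9–H being shielded by the two flanking silyloxy groups.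

Step 5
Reactants: 6 enone
Product: 7 (4R,5R,6R)-4-[(tert-butyldimethylsilyl)oxy]-6-(3-hydroxyprop-1-en-2-yl)-3-methyl-5-[(triethylsilyl)oxy]cyclohex-2-en-1-one
Conditions: SeO2 (cat.), t-BuOOH, CH2Cl2, 0 °C to rt
Reagents that add atoms: tert-butyl hydroperoxide CC(C)(C)OO
Why: With the ring olefin deactivated as an enone, SeO2-catalysed allylic hydroxylation (ene reaction then [2,3]-shift) attacks only the isopropenyl group and, following the CH3-over-CH preference, gives the C12 alcohol.

Step 6
Reactants: 7 hydroxy enone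
Product: 8 (1S,4R,5R,6S)-4-[(tert-butyldimethylsilyl)oxy]-6-(3-hydroxyprop-1-en-2-yl)-3-methyl-5-[(triethylsilyl)oxy]cyclohex-2-en-1-ol
Conditions: LiBH(s-Bu)3, THF, −78 °C; aq. NH4Cl
Reagents that add atoms: none
Why: The bulky hydride adds 1,2 to the β,β-disubstituted enone from the equatorial side, anti to the adjacent C7 side chain, so the new C6 hydroxyl is axial and cis to C7–C11 (diastereoselective ketone reduction).

Step 7
Reactants: 8 diol
Product: 9 (3aS,4R,5R,7aS)-5-[(tert-butyldimethylsilyl)oxy]-6-methyl-3-methylidene-4-[(triethylsilyl)oxy]-3a,4,5,7a-tetrahydro-1-benzofuran-2(3H)-one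
Conditions: TEMPO (cat.), PhI(OAc)2, CH2Cl2, rt
Reagents that add atoms: none
Why: TEMPO/PhI(OAc)2 oxidises the primary allylic alcohol chemoselectively, the cis C6 hydroxyl traps the enal as a lactol and a second oxidation gives the cis-fused α-methylene-γ-butyrolactone (oxidative lactonisation of a 1,4-diol).

Step 8
Reactants: 9 bicyclic lactone
Product: 10 (2R,3S)-3-{(1R,2S)-2-[(tert-butyldimethylsilyl)oxy]-3-oxo-1-[(triethylsilyl)oxy]butyl}-4-methylidene-5-oxooxolane-2-carbaldehyde
Conditions: O3, CH2Cl2/MeOH, −78 °C; Me2S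
Reagents that add atoms: ozone [O-][O+]=O
Why: Ozonolysis cleaves the trisubstituted C5=C10 olefin far faster than the electron-poor acrylate C11=C13 bond and unzips the ring into the C5 aldehyde and the C10 methyl ketone without touching C6–C9.

Step 9
Reactants: 10 keto aldehyde
Product: 11 (4S,5R)-5-(2,2-dibromoethenyl)-4-{(1R,2S)-2-[(tert-butyldimethylsilyl)oxy]-3-oxo-1-[(triethylsilyl)oxy]butyl}-3-methylideneoxolan-2-one
Conditions: CBr4, PPh3, Zn (premixed), CH2Cl2, 0 °C
Reagents that add atoms: carbon tetrabromide BrC(Br)(Br)Br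
Why: Ramirez dibromo-olefination (first stage of the Corey–Fuchs sequence) with preformed Ph3P=CBr2 converts the aldehyde only, the hindered methyl ketone being inert to this stabilised ylide.

Step 10
Reactants: 11 dibromoalkene
Product: 12 (4S,5R)-5-(2,2-dibromoethenyl)-3-[(dimethylamino)methyl]-4-{(1R,2S)-2-[(tert-butyldimethylsilyl)oxy]-3-oxo-1-[(triethylsilyl)oxy]butyl}oxolan-2-one (C11 epimers)
Conditions: Me2NH, THF, 0 °C
Reagents that add atoms: dimethylamine CNC
Why: Reversible aza-Michael addition masks the α-methylene lactone as a Mannich base so that the nucleophilic ylide of step 12 cannot add to it.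

Step 11
Reactants: 13 1-[(3-bromopropoxy)methyl]-4-methoxybenzene
Product: 14 {3-[(4-methoxybenzyl)oxy]propyl}triphenylphosphonium bromide
Conditions: PPh3, MeCN, reflux
Reagents that add atoms: triphenylphosphine c1ccc(cc1)P(c1ccccc1)c1ccccc1
Why: SN2 quaternisation of triphenylphosphine by the primary bromide gives the Wittig salt.

Step 12
Reactants: 12 masked keto lactone; 14 phosphonium bromide
Product: 16 (4S,5R)-5-(2,2-dibromoethenyl)-3-[(dimethylamino)methyl]-4-{(1R,2R,3Z)-2-[(tert-butyldimethylsilyl)oxy]-6-[(4-methoxybenzyl)oxy]-3-methyl-1-[(triethylsilyl)oxy]hex-3-en-1-yl}oxolan-2-one, via phosphorus ylide 15 (not isolated)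
Conditions: 14, KN(SiMe3)2, THF, 0 °C; then 12, −78 to −20 °C
Reagents that add atoms: none
Why: Wittig olefination of an α-silyloxy methyl ketone with a non-stabilised ylide under lithium-free conditions is Z-selective (α-alkoxy ketone effect in the kinetically formed oxaphosphetane), which places C2 cis to C9 and sets the 1(10)Z olefin.

Step 13
Reactants: 16 Mannich base
Product: 18 (4S,5R)-5-(2,2-dibromoethenyl)-4-{(1R,2R,3Z)-2-[(tert-butyldimethylsilyl)oxy]-6-[(4-methoxybenzyl)oxy]-3-methyl-1-[(triethylsilyl)oxy]hex-3-en-1-yl}-3-methylideneoxolan-2-one, via trimethylammonium iodide 17 (not isolated)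
Conditions: MeI, MeOH, rt; then aq. NaHCO3, CH2Cl2
Reagents that add atoms: none
Why: N-Methylation turns the amine into a leaving group and mild base triggers E1cB loss of trimethylamine, restoring the α-methylene lactone.

Step 14
Reactants: 18 p-methoxybenzyl ether
Product: 19 the corresponding primary C3 alcohol (6-hydroxyhexenyl side chain)
Conditions: DDQ, CH2Cl2/pH 7 buffer, 0 °C
Reagents that add atoms: none
Why: DDQ cleaves the electron-rich p-methoxybenzyl ether oxidatively via its benzylic cation while the silyl ethers, the dibromoalkene and the lactone are untouched.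

Step 15
Reactants: 19 primary alcohol
Product: 20 (4S,5R)-5-(2,2-dibromoethenyl)-4-{(1R,2R,3Z)-2-[(tert-butyldimethylsilyl)oxy]-6-iodo-3-methyl-1-[(triethylsilyl)oxy]hex-3-en-1-yl}-3-methylideneoxolan-2-one
Conditions: I2, PPh3, imidazole, CH2Cl2, 0 °C
Reagents that add atoms: iodine II
Why: Appel-type iodination converts the primary alcohol into the iodide by SN2 displacement of the alkoxyphosphonium ion.

Step 16
Reactants: 20 iodo dibromoalkene
Product: 22 ten-membered bromo lactone (target ring with Br in place of C15 and C3 trans to C6; O8–SiEt3 and O9–SiMe2t-Bu), via alkylzinc iodide 21 (not isolated)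
Conditions: Zn dust (activated with Me3SiCl and BrCH2CH2Br), THF, 40 °C; then slow addition to PdCl2[O(C6H4-2-PPh2)2] (10 mol %), THF/DMF, 50 °C, 2 mM
Reagents that add atoms: none
Why: Zinc inserts into the primary C3–I bond only (alkenyl bromides are inert under these conditions); zerovalent palladium then adds to the C4–Br bond trans to C6, the less hindered of the two, and intramolecular transmetalation followed by reductive elimination joins C3 to C4. The closest known reaction type is the trans-selective Negishi monoalkylation of 1,1-dibromo-1-alkenes with alkylzinc halides, run here in its ring-closing form. The ten-membered carbocycle is closed end to end by C(sp3)–C(sp2) reductive elimination from an eleven-membered palladacycle, with the C4=C5 olefin endocyclic. No stereocentre is created; the 4E ring geometry follows from the trans preference of the oxidative addition, and C6–C9 are untouched. The step needs ring closure to beat oligomerisation, protonation of the organozinc and β-hydride elimination: slow addition at about 2 mM, the wide-bite-angle diphosphine, and the turn imposed by the cis-fused lactone and the 1(10)Z olefin, which hold C3 near C4, secure it. The retained cis bromide is replaced by methyl in step 17.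

Step 17
Reactants: 22 macrocyclic alkenyl bromide
Product: 23 (1(10)Z,4E)-macrocycle with C15 methyl; O8–SiEt3 and O9–SiMe2t-Bu (target core, (6S,7S,8R,9R))
Conditions: Zn(CH3)2, Pd[P(t-Bu)3]2 (5 mol %), THF, 25 °C
Reagents that add atoms: dimethylzinc C[Zn]C
Why: Negishi methylation of the remaining alkenyl bromide with the bulky electron-rich Pd[P(t-Bu)3]2 catalyst proceeds with retention of olefin geometry, so C15 ends cis to C6 and the 4E olefin is complete.

Step 18
Reactants: 23 bis-silyl ether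
Product: 24 C8 alcohol (O9 still tert-butyldimethylsilylated)
Conditions: pyridinium p-toluenesulfonate, MeOH/CH2Cl2, 0 °C
Reagents that add atoms: none
Why: Mild acid methanolysis removes the triethylsilyl ether selectively because it is far more labile than the tert-butyldimethylsilyl ether on O9 (selective desilylation).

Step 19
Reactants: 25 methyl angelate
Product: 26 (2Z)-2-methylbut-2-en-1-ol
Conditions: (i-Bu)2AlH, CH2Cl2, −78 °C
Reagents that add atoms: none
Why: Hydride reduction of the conjugated ester goes 1,2 to the allylic alcohol without isomerising the Z olefin.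

Step 20
Reactants: 26 Z-allylic alcohol
Product: 27 [(2R,3S)-2,3-dimethyloxiran-2-yl]methanol
Conditions: Ti(OiPr)4, D-(−)-diethyl tartrate, t-BuOOH, 4 Å sieves, CH2Cl2, −20 °C
Reagents that add atoms: tert-butyl hydroperoxide CC(C)(C)OO
Why: Sharpless asymmetric epoxidation with D-(−)-diethyl tartrate delivers oxygen to the face of the Z-allylic alcohol that gives the (2R,3S)-epoxy alcohol (reagent control).

Step 21
Reactants: 27 epoxy alcohol
Product: 28 (2S,3S)-2,3-dimethyloxirane-2-carboxylic acid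
Conditions: RuCl3·xH2O (cat.), NaIO4, CCl4/MeCN/H2O, rt
Reagents that add atoms: sodium periodate [Na+].[O-]I(=O)(=O)=O; water O
Why: RuO4 generated catalytically from RuCl3 and NaIO4 oxidises the primary alcohol to the carboxylic acid without opening the epoxide or touching its stereocentres.

Step 22
Reactants: 24 C8 alcohol; 28 epoxy acid
Product: 29 9-O-tert-butyldimethylsilyl ether of the target
Conditions: 28, 2,4,6-trichlorobenzoyl chloride, Et3N, THF; then 24, DMAP, toluene, rt to 40 °C
Reagents that add atoms: none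
Why: Yamaguchi esterification via the mixed 2,4,6-trichlorobenzoic anhydride acylates the only free hydroxyl (O8) with retention at C8 and at both epoxide carbons.

Step 23
Reactants: 29 silyl-protected ester
Product: 30 CNP0318223.3
Conditions: HF·pyridine, pyridine/THF, 0 °C to rt
Reagents that add atoms: none
Why: Buffered HF·pyridine cleaves the remaining silyl ether under mildly acidic conditions that avoid acyl migration, epoxide opening and conjugate addition to the lactone (fluoride desilylation).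

**Compound list**

1 | (S)-(+)-carvone, (5S)-2-methyl-5-(prop-1-en-2-yl)cyclohex-2-en-1-one | CC1=CC[C@H](C(C)=C)CC1=O | starting material
2 | triethyl{[(3S)-6-methyl-3-(prop-1-en-2-yl)cyclohexa-1,5-dien-1-yl]oxy}silane (dienol ether of 1) | CC1=CC[C@H](C(C)=C)C=C1O[Si](CC)(CC)CC | intermediate
3 | (5R,6R)-2-methyl-5-(prop-1-en-2-yl)-6-[(triethylsilyl)oxy]cyclohex-2-en-1-one (silyloxy trans to isopropenyl) | CC1=CC[C@H](C(C)=C)[C@@H](O[Si](CC)(CC)CC)C1=O | intermediate
4 | (1R,5R,6R)-2-methyl-5-(prop-1-en-2-yl)-6-[(triethylsilyl)oxy]cyclohex-2-en-1-ol (OH trans to silyloxy, cis to isopropenyl) | CC1=CC[C@H](C(C)=C)[C@@H](O[Si](CC)(CC)CC)[C@@H]1O | intermediate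
5 | tert-butyl(dimethyl){[(1R,5R,6R)-2-methyl-5-(prop-1-en-2-yl)-6-[(triethylsilyl)oxy]cyclohex-2-en-1-yl]oxy}silane | CC1=CC[C@H](C(C)=C)[C@@H](O[Si](CC)(CC)CC)[C@@H]1O[Si](C)(C)C(C)(C)C | intermediate
6 | (4R,5R,6R)-4-[(tert-butyldimethylsilyl)oxy]-3-methyl-6-(prop-1-en-2-yl)-5-[(triethylsilyl)oxy]cyclohex-2-en-1-one | CC1=CC(=O)[C@H](C(C)=C)[C@@H](O[Si](CC)(CC)CC)[C@@H]1O[Si](C)(C)C(C)(C)C | intermediate
7 | (4R,5R,6R)-4-[(tert-butyldimethylsilyl)oxy]-6-(3-hydroxyprop-1-en-2-yl)-3-methyl-5-[(triethylsilyl)oxy]cyclohex-2-en-1-one | CC1=CC(=O)[C@H](C(CO)=C)[C@@H](O[Si](CC)(CC)CC)[C@@H]1O[Si](C)(C)C(C)(C)C | intermediate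
8 | (1S,4R,5R,6S)-4-[(tert-butyldimethylsilyl)oxy]-6-(3-hydroxyprop-1-en-2-yl)-3-methyl-5-[(triethylsilyl)oxy]cyclohex-2-en-1-ol (ring OH cis to the side chain) | CC1=C[C@H](O)[C@H](C(CO)=C)[C@@H](O[Si](CC)(CC)CC)[C@@H]1O[Si](C)(C)C(C)(C)C | intermediate
9 | (3aS,4R,5R,7aS)-5-[(tert-butyldimethylsilyl)oxy]-6-methyl-3-methylidene-4-[(triethylsilyl)oxy]-3a,4,5,7a-tetrahydro-1-benzofuran-2(3H)-one (cis-fused) | CC1=C[C@@H]2OC(=O)C(=C)[C@@H]2[C@@H](O[Si](CC)(CC)CC)[C@@H]1O[Si](C)(C)C(C)(C)C | intermediate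
10 | (2R,3S)-3-{(1R,2S)-2-[(tert-butyldimethylsilyl)oxy]-3-oxo-1-[(triethylsilyl)oxy]butyl}-4-methylidene-5-oxooxolane-2-carbaldehyde | O=C[C@@H]1OC(=O)C(=C)[C@@H]1[C@@H](O[Si](CC)(CC)CC)[C@H](O[Si](C)(C)C(C)(C)C)C(C)=O | intermediate
11 | (4S,5R)-5-(2,2-dibromoethenyl)-4-{(1R,2S)-2-[(tert-butyldimethylsilyl)oxy]-3-oxo-1-[(triethylsilyl)oxy]butyl}-3-methylideneoxolan-2-one | BrC(Br)=C[C@@H]1OC(=O)C(=C)[C@@H]1[C@@H](O[Si](CC)(CC)CC)[C@H](O[Si](C)(C)C(C)(C)C)C(C)=O | intermediate
12 | (4S,5R)-5-(2,2-dibromoethenyl)-3-[(dimethylamino)methyl]-4-{(1R,2S)-2-[(tert-butyldimethylsilyl)oxy]-3-oxo-1-[(triethylsilyl)oxy]butyl}oxolan-2-one (C11 epimers) | BrC(Br)=C[C@@H]1OC(=O)C(CN(C)C)[C@@H]1[C@@H](O[Si](CC)(CC)CC)[C@H](O[Si](C)(C)C(C)(C)C)C(C)=O | intermediate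
13 | 1-[(3-bromopropoxy)methyl]-4-methoxybenzene | COc1ccc(COCCCBr)cc1 | starting material
14 | {3-[(4-methoxybenzyl)oxy]propyl}triphenylphosphonium bromide | COc1ccc(COCCC[P+](c2ccccc2)(c2ccccc2)c2ccccc2)cc1.[Br-] | intermediate
15 | {3-[(4-methoxybenzyl)oxy]propylidene}triphenylphosphorane | COc1ccc(COCCC=P(c2ccccc2)(c2ccccc2)c2ccccc2)cc1 | intermediate
16 | (4S,5R)-5-(2,2-dibromoethenyl)-3-[(dimethylamino)methyl]-4-{(1R,2R,3Z)-2-[(tert-butyldimethylsilyl)oxy]-6-[(4-methoxybenzyl)oxy]-3-methyl-1-[(triethylsilyl)oxy]hex-3-en-1-yl}oxolan-2-one (C11 epimers) | BrC(Br)=C[C@@H]1OC(=O)C(CN(C)C)[C@@H]1[C@@H](O[Si](CC)(CC)CC)[C@H](O[Si](C)(C)C(C)(C)C)/C(C)=C\CCOCc1ccc(OC)cc1 | intermediate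
17 | N-methyl quaternary ammonium iodide of 16 | BrC(Br)=C[C@@H]1OC(=O)C(C[N+](C)(C)C)[C@@H]1[C@@H](O[Si](CC)(CC)CC)[C@H](O[Si](C)(C)C(C)(C)C)/C(C)=C\CCOCc1ccc(OC)cc1.[I-] | intermediate
18 | (4S,5R)-5-(2,2-dibromoethenyl)-4-{(1R,2R,3Z)-2-[(tert-butyldimethylsilyl)oxy]-6-[(4-methoxybenzyl)oxy]-3-methyl-1-[(triethylsilyl)oxy]hex-3-en-1-yl}-3-methylideneoxolan-2-one | BrC(Br)=C[C@@H]1OC(=O)C(=C)[C@@H]1[C@@H](O[Si](CC)(CC)CC)[C@H](O[Si](C)(C)C(C)(C)C)/C(C)=C\CCOCc1ccc(OC)cc1 | intermediate
19 | (4S,5R)-5-(2,2-dibromoethenyl)-4-{(1R,2R,3Z)-2-[(tert-butyldimethylsilyl)oxy]-6-hydroxy-3-methyl-1-[(triethylsilyl)oxy]hex-3-en-1-yl}-3-methylideneoxolan-2-one | BrC(Br)=C[C@@H]1OC(=O)C(=C)[C@@H]1[C@@H](O[Si](CC)(CC)CC)[C@H](O[Si](C)(C)C(C)(C)C)/C(C)=C\CCO | intermediate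
20 | (4S,5R)-5-(2,2-dibromoethenyl)-4-{(1R,2R,3Z)-2-[(tert-butyldimethylsilyl)oxy]-6-iodo-3-methyl-1-[(triethylsilyl)oxy]hex-3-en-1-yl}-3-methylideneoxolan-2-one | BrC(Br)=C[C@@H]1OC(=O)C(=C)[C@@H]1[C@@H](O[Si](CC)(CC)CC)[C@H](O[Si](C)(C)C(C)(C)C)/C(C)=C\CCI | intermediate
21 | C3 alkylzinc iodide derived from 20 | BrC(Br)=C[C@@H]1OC(=O)C(=C)[C@@H]1[C@@H](O[Si](CC)(CC)CC)[C@H](O[Si](C)(C)C(C)(C)C)/C(C)=C\CC[Zn]I | intermediate
22 | ten-membered bromo lactone: target ring system with Br in place of the C15 methyl (Br cis to C6, C3 trans to C6), 1(10)Z, O8–SiEt3, O9–SiMe2t-Bu, C6–C9 as in the target | C=C1C(=O)O[C@H]2/C=C(\Br)CC/C=C(/C)[C@@H](O[Si](C)(C)C(C)(C)C)[C@H](O[Si](CC)(CC)CC)[C@@H]12 | intermediate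
23 | (6S,7S,8R,9R)-9-[(tert-butyldimethylsilyl)oxy]-8-[(triethylsilyl)oxy]germacra-1(10)Z,4E,11(13)-trien-12,6-olide | C=C1C(=O)O[C@H]2/C=C(\C)CC/C=C(/C)[C@@H](O[Si](C)(C)C(C)(C)C)[C@H](O[Si](CC)(CC)CC)[C@@H]12 | intermediate
24 | 8-hydroxy-9-[(tert-butyldimethylsilyl)oxy]germacra-1(10)Z,4E,11(13)-trien-12,6-olide, C6–C9 as in the target | C=C1C(=O)O[C@H]2/C=C(\C)CC/C=C(/C)[C@@H](O[Si](C)(C)C(C)(C)C)[C@H](O)[C@@H]12 | intermediate
25 | methyl angelate, methyl (2Z)-2-methylbut-2-enoate | C/C=C(/C)C(=O)OC | starting material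
26 | (2Z)-2-methylbut-2-en-1-ol | C/C=C(/C)CO | intermediate
27 | [(2R,3S)-2,3-dimethyloxiran-2-yl]methanol | OC[C@@]1(C)O[C@H]1C | intermediate
28 | (2S,3S)-2,3-dimethyloxirane-2-carboxylic acid (epoxyangelic acid) | OC(=O)[C@@]1(C)O[C@H]1C | intermediate
29 | 9-O-tert-butyldimethylsilyl ether of the target, (6S,7S,8R,9R) | C=C1C(=O)O[C@H]2/C=C(\C)CC/C=C(/C)[C@@H](O[Si](C)(C)C(C)(C)C)[C@H](OC(=O)[C@@]3(C)O[C@H]3C)[C@@H]12 | intermediate
30 | CNP0318223.3, (6S,7S,8R,9R)-9-hydroxy-12-oxogermacra-1(10)Z,4E,11(13)-trien-12,6-olid-8-yl (2S,3S)-2,3-dimethyloxirane-2-carboxylate | C=C1C(=O)O[C@H]2/C=C(\C)CC/C=C(/C)[C@@H](O)[C@H](OC(=O)[C@@]3(C)O[C@H]3C)[C@@H]12 | target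

**Step count.** Total: 23 steps. Longest linear sequence: 19 steps from (S)-carvone (steps 1–10, 12–18, 22, 23).

**Steps most likely to fail, with fallbacks**

Step 16 (key ring closure). Ring closure may lose to oligomerisation or to protonation of the alkylzinc. The bromoalkenyl–palladium species may also isomerise before transmetalation and couple at the cis position. Fallback: starting again from 20, the same bond is closed without a preformed organozinc by nickel-catalysed reductive cross-electrophile coupling (NiCl2(dme), 4,4′-di-tert-butyl-2,2′-bipyridine, Mn, NaI, DMA, slow addition). The C3 radical released from the iodide is captured by the alkenylnickel formed at the trans C4–Br bond. This returns to the route at 22 and makes no new compound (F0).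

Step 4 (allylic oxidation). Hydrogen abstraction may occur at C9–H or at the allylic positions of the isopropenyl group instead of at C6, or the product may over-oxidise. Fallback: from 4, hydroxyl-directed epoxidation (VO(acac)2, t-BuOOH, CH2Cl2) of the ring olefin syn to O9 gives the cis-epoxy alcohol F1, leaving the isopropenyl group untouched. Silylation (t-BuMe2SiOTf, 2,6-lutidine) gives the epoxy silyl ether F2. Sodium phenylselenide (from PhSeSePh and NaBH4, EtOH) opens it trans-diaxially at C5 to the β-hydroxy selenide F3. H2O2 oxidation and selenoxide syn-elimination away from the carbinol give the tertiary allylic alcohol F4 (C10–OH, C5=C6). Oxidative 1,3-transposition with pyridinium chlorochromate, [C5H5NH][CrO3Cl], then returns to the route at 6.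

Step 12 (Z-selective Wittig). The ylide may act as a base, enolising the C10 ketone and triggering β-elimination of the C8 silyloxy group, or the Z/E control may erode. Fallback: from 14, aqueous NaOH gives the phosphine oxide F5. Its lithio derivative (n-BuLi, THF, −78 °C) adds to 12 to give β-hydroxy phosphine oxides, from which the diastereomer F6 is separated by chromatography. NaH in DMF then eliminates diphenylphosphinate syn-stereospecifically (Horner–Wittig), giving only the Z olefin and returning to the route at 16.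

**Further compounds**

F0 | step 16 | none | none
F1 | step 4 | C5–C10 epoxide of 4, oxirane oxygen syn to the C9 hydroxyl | C[C@@]12O[C@@H]1C[C@H](C(C)=C)[C@@H](O[Si](CC)(CC)CC)[C@@H]2O
F2 | step 4 | tert-butyldimethylsilyl ether of F1 | C[C@@]12O[C@@H]1C[C@H](C(C)=C)[C@@H](O[Si](CC)(CC)CC)[C@@H]2O[Si](C)(C)C(C)(C)C
F3 | step 4 | β-hydroxy selenide: C5–SePh anti to the tertiary C10 hydroxyl | C[C@@]1(O)[C@@H]([Se]c2ccccc2)C[C@H](C(C)=C)[C@@H](O[Si](CC)(CC)CC)[C@@H]1O[Si](C)(C)C(C)(C)C
F4 | step 4 | tertiary allylic alcohol: C10 carbinol with C5=C6 olefin | C[C@@]1(O)C=C[C@H](C(C)=C)[C@@H](O[Si](CC)(CC)CC)[C@@H]1O[Si](C)(C)C(C)(C)C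
F5 | step 12 | {3-[(4-methoxybenzyl)oxy]propyl}diphenylphosphine oxide | COc1ccc(COCCCP(=O)(c2ccccc2)c2ccccc2)cc1
F6 | step 12 | β-hydroxy phosphine oxide adduct of 12 (C10 carbinol, C1 phosphinoyl; the diastereomer whose syn elimination gives the Z olefin) | BrC(Br)=C[C@@H]1OC(=O)C(CN(C)C)[C@@H]1[C@@H](O[Si](CC)(CC)CC)[C@H](O[Si](C)(C)C(C)(C)C)[C@](C)(O)[C@@H](CCOCc1ccc(OC)cc1)P(=O)(c1ccccc1)c1ccccc1
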